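The product you wanted quickly is monomer in chains with its crystals, as a fraction of the free monomer charged. Your hunch was that it follows the initiator, and we agree, but the two runs at 12 min stand closer to the root of the initiator than to the initiator itself.

all flasks: free monomer 0.20 M
- winter: protic impurity 0.040 M; initiator 1.4 mM; run made earlier
- autumn: protic impurity 0.040 M; initiator 2.2 mM; run made earlier
- flask: protic impurity 0.0400 M; initiator 1.0 mM; time 12 min

| run | time / min | monomer in chains / % | crystals / % |
|---|---|---|---|
| winter | 1.50 | 5.5 | 3.5 |
| winter | 4.00 | 13.4 | 10.7 |
| winter | 8.00 | 21.5 | 18.4 |
| winter | 12.0 | 25.8 | 24.1 |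
| autumn | 1.50 | 6.8 | 4.9 |
| autumn | 4.00 | 14.5 | 15.0 |
| autumn | 8.00 | 24.8 | 23.0 |
| autumn | 12.0 | 32.1 | 29.5 |

(readings scatter by 0.5 percentage points)

1. amount of monomer in chains and crystals together at 12 min, in percent of the free monomer charged
2. concentration of monomer in chains in solution at 12 min, in percent of saturation

- what is said of monomer in chains includes crystals
- crystals is a solid; its amount is given per volume of the solution
- what may be going on: free monomer <-> dormant form; protic impurity + free monomer -> quenched substrate; free monomer + growing radical -> monomer in chains + growing radical; 2 growing radical -> dead chain; initiator -> 2 initiating radical; crystals <-> monomer in chains; free monomer + initiating radical -> growing radical + monomer in chains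

- Growing radicals born in proportion to the initiator and dying in pairs stand in proportion to its root, a steady state, and the runs and the flask differ in initiator while free monomer and protic impurity are charged alike.
- So we rescale: the winter run's 25.8% at 1.4 mM becomes 21.8% on the flask's 1.0 mM, and the autumn run's 32.1% becomes 21.6%.
- These differ by 0.20 percentage points, against a scatter of 0.5 points, so we commit to their mean, 21.7%, the root-scaled yield: chains at 12 min times the root of the flask's initiator over the run's.
- For saturation we say at or a little above it and nothing sharper: chains less crystals read 1.7 points and 2.6 points at 12 min, each carrying the scatter of two readings.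
- The forecast gave 22% and 100%, holding that “crystallisation keeps pace”.
- The flask gives 22.6%, which is 0.90 points above our root-scaled yield, and 109% of saturation.

    free monomer ⇌ dormant form (K = 1.30, k = 0.0901 min⁻¹)
    protic impurity + free monomer → quenched substrate (k = 0.673 L mol⁻¹ min⁻¹)
    free monomer + growing radical → monomer in chains + growing radical, rate k3*[growing radical]*[free monomer] (k = 5.12 × 10⁵ L mol⁻¹ min⁻¹)
    2 growing radical → dead chain (k = 3.00 × 10⁷ L mol⁻¹ s⁻¹)
    initiator → 2 initiating radical (k = 0.00902 min⁻¹)
    crystals ⇌ monomer in chains, rate k6*(cs6 - [monomer in chains]) while solid is left; crystals form when [monomer in chains] > cs6 (solubility = 2.90 mM, k = 8.38 min⁻¹)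
    free monomer + initiating radical → growing radical + monomer in chains (k = 2.60 × 10⁵ L mol⁻¹ s⁻¹)

- Termination in pairs is the main reason this flask holds 22.6% at 12 min: the same run without that step gives 97.3%. On the neighbour with 0.0040 M of initiator, the root-scaled yield predicts 43.4%, and that flask stores 39.0%. At 12 min that neighbour's growing radical stands at twice the level in our flask, as the root says, while its free monomer is down to 21% against 30%.

The data are calculated with made-up constants.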